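The retrosynthesis cuts three things in order. First the C7–O benzoyl bond, then the two acyl–O bonds of a temporary cyclic carbonate spanning C6–O and C7–O, and last the C6–O bond itself, with the diene shifted back so that this oxygen sits on C4.
Enabling feature: the ring carries a C1=C2–C3=C4 diene flanked by C5–OBz and C6–OH. This is the 1,5-transposed (vinylogous allylic) isomer of a C6=C1–C2=C3 diene oxygenated at C4 and C5. The C7 oxygen on C1 stands 1,3 to C6, so one CO2 unit can bridge C7–O and C6–O as a 1,3-dioxan-2-one.
Forward: the carbocycle comes intact from (−)-shikimic acid. An oxirane is closed on C3–C4, the ester is reduced to C7–OH, and the oxirane is turned into C2=C3 plus C4–OH. The dioxanone ring closes in the palladium step and is opened again before the last benzoylation.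
Stereochemistry: C5 is shikimate C3, inverted in a Mitsunobu benzoylation. C6 is set from C4 (shikimate C4, untouched until then) by double inversion through palladium. Its oxygen therefore lands trans to the C5 benzoate, which gives the (5R,6R) enantiomer.

Key step: step 10

Remark: target numbering is used for every compound (C1 bears C7; shikimate C1, C2, C3, C4, C5, C6 = target C1, C6, C5, C4, C3, C2); "top" is the face of the C4 oxygen of shikimic acid and of the final C6–OH, "bottom" is the face of the final C5 benzoate; TBS = tert-butyldimethylsilyl, dppe = 1,2-bis(diphenylphosphino)ethane; intermediate 15 is drawn as its C4 σ-form without dppe.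

Step 1
Reactants: 1 (−)-shikimic acid
Product: 2 methyl (−)-shikimate
Conditions: MeOH, camphor-10-sulfonic acid (cat.), reflux
Reagents that add atoms: methanol, CO
Why: Fischer esterification of an unhindered conjugated acid in methanol as solvent, which touches no stereocentre.

Step 2
Reactants: 2 methyl (−)-shikimate
Product: 3 (3S,4R,5R)-epoxy ester (C7 methyl ester; C1=C6; C5–OH top; C3–C4 oxirane top)
Conditions: PPh3, DIAD, THF, 0 °C → rt
Reagents that add atoms: none
Why: Mitsunobu cyclodehydration, a reaction type shown on this very triol, in which the unhindered C3 hydroxyl is activated by PPh3/DIAD and displaced by the trans-vicinal C4 oxygen, so that C3 is inverted, C4–O keeps its configuration and the oxirane lies on the top face, cis to the untouched C5 hydroxyl.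

Step 3
Reactants: 3 epoxy ester
Product: 4 (3S,4R,5R)-epoxy diol (C7–OH; C1=C6; C5–OH top; C3–C4 oxirane top)
Conditions: iBu2AlH (3.3 equiv), CH2Cl2, −78 °C; aq. potassium sodium tartrate
Reagents that add atoms: none
Why: 1,2-reduction of a conjugated ester with iBu2AlH, which at −78 °C is far faster than hydride opening of a dialkyl oxirane (the usual passage from epoxy enoates to epoxy allylic alcohols), with one extra equivalent covering the free hydroxyl.

Step 4
Reactants: 4 epoxy diol
Product: 5 (3S,4R,5R)-C7 TBS ether with free C5–OH
Conditions: TBSCl (1.05 equiv), imidazole, CH2Cl2, 0 °C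
Reagents that add atoms: tert-butyldimethylsilyl chloride, CC(C)(C)[Si](C)(C)Cl
Why: chemoselective silylation, in which the bulky silyl chloride takes the primary allylic hydroxyl well ahead of the secondary C5 hydroxyl next to the oxirane.

Step 5
Reactants: 5 C7 TBS ether; 6 benzoic acid
Product: 7 (3S,4S,5S)-epoxy benzoate (C7–OTBS; C1=C6; C5–OBz bottom; C3–C4 oxirane top)
Conditions: PPh3, DIAD, BzOH, THF, 0 °C → rt
Reagents that add atoms: benzoic acid (6), O=C(O)c1ccccc1
Why: Mitsunobu esterification with SN2 inversion at the secondary allylic carbinol, which sets the final C5 configuration because benzoate enters from the bottom face, anti to the oxirane oxygen, while the SN2' alternative would need attack at the fully substituted C1.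

Step 6
Reactants: 7 epoxy benzoate
Product: 8 (3R,4R,5S)-hydroxy selenide (C7–OTBS; C1=C6; C5–OBz bottom; C4–OH top; C3–SePh bottom)
Conditions: (PhSe)2, NaBH4, EtOH, 0 °C → rt
Reagents that add atoms: diphenyl diselenide, c1ccc(cc1)[Se][Se]c1ccccc1
Why: first half of the Sharpless–Lauer epoxide-to-allylic-alcohol sequence, in which the soft and weakly basic selenolate opens the oxirane by anti SN2 attack at C3, the carbon remote from the electron-withdrawing and shielding C5 benzoate, so that C4–OH keeps the shikimate configuration.

Step 7
Reactants: 8 hydroxy selenide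
Product: 10 (4S,5S)-dienol (C7–OTBS; C6=C1–C2=C3; C5–OBz bottom; C4–OH top), via selenoxide 9 (not isolated)
Conditions: mCPBA (1.0 equiv), CH2Cl2, −78 °C; then Et3N, −78 °C → rt
Reagents that add atoms: none
Why: selenoxide syn-elimination, in which selenium is oxidised chemoselectively in the cold and on warming takes the cis allylic C2 hydrogen rather than the carbinol C4 hydrogen (the normal regiochemistry of β-hydroxy selenoxides), giving the conjugated diene without touching C4 or C5.

Step 8
Reactants: 10 dienol; 11 methyl chloroformate
Product: 12 (4S,5S)-silyl dienyl carbonate (C7–OTBS; C5–OBz bottom; C4–OCO2Me top)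
Conditions: ClCO2Me, pyridine, DMAP (cat.), CH2Cl2, 0 °C
Reagents that add atoms: methyl chloroformate (11), COC(=O)Cl
Why: standard acylation of a secondary allylic alcohol with a chloroformate, safe for the diene because the base is mild and neither ester has an anti-periplanar hydrogen for E2 aromatisation (each ring hydrogen is cis to the neighbouring ester).

Step 9
Reactants: 12 silyl dienyl carbonate
Product: 13 (4S,5S)-dienyl carbonate with free C7–OH (C6=C1–C2=C3; C5–OBz bottom; C4–OCO2Me top)
Conditions: HF·pyridine, pyridine, THF, 0 °C
Reagents that add atoms: none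
Why: fluoride-driven cleavage of a primary silyl ether with pyridine-buffered HF, a medium neither basic enough to move or cleave the esters nor acidic enough to ionise the dienyl carbonate.

Step 10
Reactants: 13 dienyl carbonate with free C7–OH; 14 carbon dioxide
Product: 16 (5R,6R)-cyclic carbonate (1,3-dioxan-2-one across C6–O and C7–O; C1=C2–C3=C4; C5–OBz bottom), via palladium dienyl hemicarbonate 15 (not isolated)
Conditions: Pd2(dba)3·CHCl3 (2.5 mol %), dppe (6 mol %), CO2 (1 atm), THF, 0 °C → rt
Reagents that add atoms: carbon dioxide (14), O=C=O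
Why: Proposed new method: zerovalent palladium binds C2=C3 on the bottom face and expels the top-face C4 carbonate (a far better leaving group than the C5 benzoate) with inversion; the departing methyl carbonate collapses to CO2 and methoxide, which deprotonates C7–OH so that CO2 is taken up as the tethered hemicarbonate of dienyl complex 15. The metal then moves suprafacially along the conjugated C4–C3–C2–C1–C6 array from the C2–C3–C4 to the C6–C1–C2 allyl form, and the hemicarbonate oxygen attacks C6 from the top face, anti to palladium, which makes the C6–O bond and leaves the C1=C2–C3=C4 diene. The closest known reaction types are the palladium-catalysed CO2 elimination–fixation of 4-(methoxycarbonyloxy)but-2-en-1-ols to vinyl cyclic carbonates and the terminus-selective Tsuji–Trost substitution of 2,4-dienyl carbonates, neither of which has been used for a 1,5-oxygen shift on a cyclohexadiene. The 1,3-dioxan-2-one closes in a 6-endo mode, because the tether hangs on the central allyl carbon C1 and both C1 and C6 become ring members. The C6 stereocentre is controlled by the C4 stereocentre through double inversion, so oxygen returns on the face the leaving group left, trans to the C5 benzoate. C4 is beyond the reach of the tether but C2 is as near as C6, so C6 selectivity is expected from the preference of dienylpalladium for attack at a terminus and from reversibility (a doubly allylic C2 carbonate re-ionises and drains to the conjugated diene), while aromatisation is held back because C5–H lies anti to the metal (no syn β-hydride elimination), no external base is added and the CO2 atmosphere keeps alkoxide masked as weakly basic carbonate.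

Step 11
Reactants: 16 cyclic carbonate
Product: 17 (5R,6R)-diol (C7–OH; C6–OH top; C5–OBz bottom; C1=C2–C3=C4)
Conditions: LiOH (1.1 equiv), THF–H2O, 0 °C; aq. NaH2PO4
Reagents that add atoms: none
Why: saponification that uses the higher electrophilicity of a six-membered cyclic carbonate over a secondary benzoate, since a single addition of hydroxide opens the ring and the carbonate unit leaves as hydrogencarbonate, so one equivalent of LiOH in the cold suffices and both C–O bonds, and with them C5 and C6, stay intact.

Step 12
Reactants: 17 diol; 18 benzoyl chloride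
Product: 19 [(5R,6R)-5-(benzoyloxy)-6-hydroxycyclohexa-1,3-dien-1-yl]methyl benzoate (target)
Conditions: BzCl (1.05 equiv), 2,4,6-collidine, CH2Cl2, −40 °C → 0 °C
Reagents that add atoms: benzoyl chloride (18), O=C(Cl)c1ccccc1
Why: chemoselective acylation, in which one equivalent of acid chloride with a hindered pyridine base at low temperature takes the primary allylic C7 hydroxyl ahead of the secondary C6 hydroxyl crowded by C1 and the C5 benzoate.

Compound list
1 | (−)-shikimic acid, (3R,4S,5R)-3,4,5-trihydroxycyclohex-1-ene-1-carboxylic acid | OC(=O)C1=C[C@@H](O)[C@@H](O)[C@H](O)C1 | starting material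
2 | methyl (−)-shikimate | COC(=O)C1=C[C@@H](O)[C@@H](O)[C@H](O)C1 | intermediate
3 | (3S,4R,5R)-epoxy ester: C7 methyl ester, C1=C6, C5–OH top, C3–C4 oxirane top | COC(=O)C1=C[C@@H](O)[C@H]2O[C@H]2C1 | intermediate
4 | (3S,4R,5R)-epoxy diol: C7–OH, C1=C6, C5–OH top, C3–C4 oxirane top | OCC1=C[C@@H](O)[C@H]2O[C@H]2C1 | intermediate
5 | (3S,4R,5R)-C7 TBS ether of 4, C5–OH free | CC(C)(C)[Si](C)(C)OCC1=C[C@@H](O)[C@H]2O[C@H]2C1 | intermediate
6 | benzoic acid | O=C(O)c1ccccc1 | starting material
7 | (3S,4S,5S)-epoxy benzoate: C7–OTBS, C1=C6, C5–OBz bottom, C3–C4 oxirane top | CC(C)(C)[Si](C)(C)OCC1=C[C@H](OC(=O)c3ccccc3)[C@H]2O[C@H]2C1 | intermediate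
8 | (3R,4R,5S)-hydroxy selenide: C7–OTBS, C1=C6, C5–OBz bottom, C4–OH top, C3–SePh bottom | CC(C)(C)[Si](C)(C)OCC1=C[C@H](OC(=O)c2ccccc2)[C@@H](O)[C@H]([Se]c2ccccc2)C1 | intermediate
9 | selenoxide of 8 (either configuration at selenium) | CC(C)(C)[Si](C)(C)OCC1=C[C@H](OC(=O)c2ccccc2)[C@@H](O)[C@H]([Se](=O)c2ccccc2)C1 | intermediate
10 | (4S,5S)-dienol: C7–OTBS, C6=C1–C2=C3, C5–OBz bottom, C4–OH top | CC(C)(C)[Si](C)(C)OCC1=C[C@H](OC(=O)c2ccccc2)[C@@H](O)C=C1 | intermediate
11 | methyl chloroformate | COC(=O)Cl | starting material
12 | (4S,5S)-silyl dienyl carbonate: C7–OTBS, C5–OBz bottom, C4–OCO2Me top | CC(C)(C)[Si](C)(C)OCC1=C[C@H](OC(=O)c2ccccc2)[C@@H](OC(=O)OC)C=C1 | intermediate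
13 | (4S,5S)-dienyl carbonate with free C7–OH (key-step precursor) | OCC1=C[C@H](OC(=O)c2ccccc2)[C@@H](OC(=O)OC)C=C1 | intermediate
14 | carbon dioxide | O=C=O | starting material
15 | palladium dienyl hemicarbonate (C4 σ-form, palladium bottom, dppe omitted) | [O-]C(=O)OCC1=C[C@H](OC(=O)c2ccccc2)[C@H]([Pd+])C=C1 | intermediate
16 | (5R,6R)-cyclic carbonate: 1,3-dioxan-2-one across C6–O (top) and C7–O, C1=C2–C3=C4, C5–OBz bottom | O=C1OCC2=CC=C[C@@H](OC(=O)c3ccccc3)[C@@H]2O1 | intermediate
17 | (5R,6R)-diol: C7–OH, C6–OH top, C5–OBz bottom | OCC1=CC=C[C@@H](OC(=O)c2ccccc2)[C@@H]1O | intermediate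
18 | benzoyl chloride | O=C(Cl)c1ccccc1 | starting material
19 | [(5R,6R)-5-(benzoyloxy)-6-hydroxycyclohexa-1,3-dien-1-yl]methyl benzoate | O=C(OCC1=CC=C[C@@H](OC(=O)c2ccccc2)[C@@H]1O)c1ccccc1 | target

Total step count: 12. Longest linear sequence: 12 steps (1 → 19).

Steps most likely to fail

Step 10.
- What may go wrong:
  - loss of the C5 proton, which lies anti to the metal, from the dienyl complex to carbonate or methoxide, leading to aromatisation;
  - ring closure at C2 instead of C6;
  - capture of the dienyl cation by methanol;
  - re-ionisation of the product by the catalyst.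
- Fallback, known chemistry only, from 10 back to 17. The C4 hydroxyl of dienol 10 directs VO(acac)2/tBuOOH epoxidation to the top face of C2=C3 and gives the vinyl epoxide F1. Pd(PPh3)4-catalysed cis-1,4-opening with levulinic acid follows: ionisation at C2 with inversion, then carboxylate attack at C6 anti to the metal. This places oxygen on the top face of C6 and gives the C6 levulinate C3,C4-cis-diol F2. Thiocarbonyldiimidazole converts the cis-diol into the cyclic thionocarbonate F3. Corey–Winter olefination in its Corey–Hopkins form (1,3-dimethyl-2-phenyl-1,3,2-diazaphospholidine, 40 °C) removes both oxygens and sets C3=C4 in the diene levulinate F4. Hydrazine acetate takes off the levulinate to give the C7 silyl ether of the diol F5, and HF·pyridine frees C7–OH, which rejoins the route at 17.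

Step 11.
- What may go wrong: competing saponification of the C5 benzoate, and base-induced benzoyl migration from C5–O to the freed C6–O.
- Fallback, from 16 directly to 19. Exhaustive methanolysis (K2CO3, MeOH, rt) strips the carbonate and the benzoate and gives the base-stable trans-triol F6. A regioselective double benzoylation with 18 (2.1 equiv, pyridine, CH2Cl2, −40 °C) then takes the primary C7 hydroxyl and the less crowded C5 hydroxyl. C6–OH stays free because it is squeezed between C1–CH2OBz and C5. Steps 11 and 12 are replaced.

Step 6.
- What may go wrong: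
  - benzoyl migration to the liberated C4 alkoxide;
  - ethanolysis of the benzoate in the basic selenolate medium;
  - incomplete regioselectivity of the ring opening.
- Fallback, from 7 back to 12. Li2NiBr4 (THF, 0 °C) should open the oxirane at C3 under nearly neutral conditions and give the trans-bromohydrin F7 (C3–Br bottom, C4–OH top). Reagent 11 with pyridine converts it into the bromo carbonate F8. DBU (toluene, rt) then removes HBr by anti E2 through the top-face allylic C2 hydrogen; the C4 hydrogen is cis to bromine and cannot compete. This delivers 12, and steps 6 to 8 are replaced.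

Further compounds
F1 | step 10 | vinyl epoxide: C7–OTBS, C1=C6, C5–OBz bottom, C4–OH top, C2–C3 oxirane top | CC(C)(C)[Si](C)(C)OCC1=C[C@H](OC(=O)c2ccccc2)[C@@H](O)[C@H]3O[C@H]31
F2 | step 10 | C6 levulinate C3,C4-cis-diol: C7–OTBS, C1=C2, C3–OH top, C4–OH top, C5–OBz bottom, C6–O-levulinoyl top | CC(C)(C)[Si](C)(C)OCC1=C[C@H](O)[C@H](O)[C@@H](OC(=O)c2ccccc2)[C@@H]1OC(=O)CCC(C)=O
F3 | step 10 | C3,C4-cyclic thionocarbonate of F2 | CC(C)(C)[Si](C)(C)OCC1=C[C@@H]2OC(=S)O[C@@H]2[C@@H](OC(=O)c3ccccc3)[C@@H]1OC(=O)CCC(C)=O
F4 | step 10 | diene levulinate: C7–OTBS, C1=C2–C3=C4, C5–OBz bottom, C6–O-levulinoyl top | CC(C)(C)[Si](C)(C)OCC1=CC=C[C@@H](OC(=O)c2ccccc2)[C@@H]1OC(=O)CCC(C)=O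
F5 | step 10 | C7 silyl ether of diol 17 | CC(C)(C)[Si](C)(C)OCC1=CC=C[C@@H](OC(=O)c2ccccc2)[C@@H]1O
F6 | step 11 | trans-triol: C7–OH, C6–OH top, C5–OH bottom, C1=C2–C3=C4 | OCC1=CC=C[C@@H](O)[C@@H]1O
F7 | step 6 | trans-bromohydrin: C7–OTBS, C1=C6, C5–OBz bottom, C4–OH top, C3–Br bottom | CC(C)(C)[Si](C)(C)OCC1=C[C@H](OC(=O)c2ccccc2)[C@@H](O)[C@H](Br)C1
F8 | step 6 | bromo carbonate: C4 methyl carbonate of F7 | CC(C)(C)[Si](C)(C)OCC1=C[C@H](OC(=O)c2ccccc2)[C@@H](OC(=O)OC)[C@H](Br)C1
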